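## Retrosynthetic overview
1. Target ⇒ protected erythro (7R,8S) arylglycerol β-aryl ether, by removing the phenolic O-benzyl group (hydrogenolysis) and two TBS ethers (fluoride).
2. Erythro C7-OH ⇒ Mitsunobu inversion of the threo (7S,8S) alcohol. C9H2OH ⇒ reductive removal of an oxazolidinone auxiliary.
3. Key C7–C8 bond ⇒ intermolecular Evans boron syn-aldol of an N-(aryloxyacetyl)-(R)-4-benzyloxazolidinone with O-benzylvanillin. This fixes C8 for good and C7 provisionally.
4. Aryloxyacetyl fragment ⇒ syringaldehyde + ethyl bromoacetate (Williamson C8–O bond), then CHO → CH2OTBS and ester → acid → imide.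
5. No ring is formed. Ring A (vanillin), ring B (syringaldehyde) and the auxiliary ring are all bought.

Assumption: CIP analysis of the given SMILES gives (7R,8S), the erythro isomer. Lignan numbering is used: C7 is the benzylic carbinol carbon, C8 the aryloxy-bearing carbon, C9 the CH2OH carbon. TBS = tert-butyldimethylsilyl.

## Route

Step 1
Reactants: 1 vanillin
Product: 2 4-(benzyloxy)-3-methoxybenzaldehyde (O-benzylvanillin)
Conditions: BnBr (1.1 equiv), K2CO3 (1.5 equiv), DMF, rt to 60 °C
Reagents that add atoms: benzyl bromide, BrCc1ccccc1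
Why: Williamson ether synthesis (SN2 of the phenoxide on benzyl bromide) masks the acidic phenol with a group that survives boron enolate, hydride, Mitsunobu, carbonate and fluoride conditions; no stereocentre is involved.

Step 2
Reactants: 3 syringaldehyde; 4 ethyl bromoacetate
Product: 5 ethyl 2-(4-formyl-2,6-dimethoxyphenoxy)acetate
Conditions: K2CO3 (2 equiv), DMF, 60 °C
Reagents that add atoms: none
Why: Williamson ether synthesis in which the acidic syringyl phenoxide displaces bromide from a very SN2-active α-bromo ester, so the future C8–O bond is made before any stereocentre exists.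

Step 3
Reactants: 5 ethyl 2-(4-formyl-2,6-dimethoxyphenoxy)acetate
Product: 6 ethyl 2-[4-(hydroxymethyl)-2,6-dimethoxyphenoxy]acetate
Conditions: NaBH4 (0.5 equiv), EtOH, 0 °C, 30 min; aqueous work-up
Reagents that add atoms: none
Why: Chemoselective borohydride reduction, because the aryl aldehyde reacts within minutes at 0 °C while the ethyl ester is practically inert to a small charge of NaBH4 in EtOH.

Step 4
Reactants: 6 ethyl 2-[4-(hydroxymethyl)-2,6-dimethoxyphenoxy]acetate
Product: 7 ethyl 2-[4-(TBSO-methyl)-2,6-dimethoxyphenoxy]acetate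
Conditions: TBSCl (1.2 equiv), imidazole (2 equiv), CH2Cl2, 0 °C to rt
Reagents that add atoms: tert-butyldimethylsilyl chloride, CC(C)(C)[Si](C)(C)Cl
Why: Standard silyl ether protection of a primary alcohol, so that it cannot be acylated in step 6, bind n-Bu2BOTf in step 7 or compete in the Mitsunobu step.

Step 5
Reactants: 7 ethyl 2-[4-(TBSO-methyl)-2,6-dimethoxyphenoxy]acetate
Product: 8 2-[4-(TBSO-methyl)-2,6-dimethoxyphenoxy]acetic acid
Conditions: LiOH·H2O (2 equiv), THF/H2O (3:1), 0 °C to rt; then cold 0.5 M HCl to pH 4, EtOAc extraction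
Reagents that add atoms: lithium hydroxide, [Li+].[OH-]
Why: Saponification (acyl-oxygen ester hydrolysis) of an unhindered activated ester; the alkyl TBS ether tolerates LiOH and a brief cold acidification to pH 4.

Step 6
Reactants: 8 2-[4-(TBSO-methyl)-2,6-dimethoxyphenoxy]acetic acid; 9 (R)-4-benzyl-1,3-oxazolidin-2-one
Product: 11 (4R)-4-benzyl-3-{2-[4-(TBSO-methyl)-2,6-dimethoxyphenoxy]acetyl}-1,3-oxazolidin-2-one, via mixed pivalic anhydride 10 (not isolated)
Conditions: PivCl (1.05 equiv), Et3N (2.5 equiv), THF, −20 °C, 1 h; then LiCl (1.1 equiv), 9 (1.0 equiv), −20 °C to rt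
Reagents that add atoms: pivaloyl chloride, CC(C)(C)C(=O)Cl (its atoms stay in 10 only)
Why: N-acylation through a mixed anhydride, in which the auxiliary attacks the unhindered aryloxyacetyl carbonyl and not the tert-butyl-shielded one; the bought stereocentre is untouched.

Step 7
Reactants: 11 (4R)-4-benzyl-3-{2-[4-(TBSO-methyl)-2,6-dimethoxyphenoxy]acetyl}-1,3-oxazolidin-2-one; 2 4-(benzyloxy)-3-methoxybenzaldehyde
Product: 14 (4R)-4-benzyl-3-{(2R,3S)-3-[4-(benzyloxy)-3-methoxyphenyl]-2-[4-(TBSO-methyl)-2,6-dimethoxyphenoxy]-3-hydroxypropanoyl}-1,3-oxazolidin-2-one (Evans-syn adduct), via Z-dibutylboron enolate 12 (not isolated), via dibutylboron aldolate 13 (not isolated)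
Conditions: n-Bu2BOTf (1.2 equiv), Et3N (1.4 equiv), CH2Cl2, −78 to 0 °C; 2 (1.15 equiv), −78 to 0 °C; then pH 7 phosphate buffer, MeOH, 30% H2O2, 0 °C
Reagents that add atoms: dibutylboron triflate, CCCCB(CCCC)OS(=O)(=O)C(F)(F)F (its Bu2B group stays in 12 and 13 only)
Why: Evans boron aldol in which the Z-enolate adds to the non-enolisable aldehyde through a dipole-minimised Zimmerman–Traxler chair on the face away from the auxiliary benzyl group, so the (R)-auxiliary gives the syn adduct (expected dr above 20:1) with C8 in its final spatial arrangement and C7 as S.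

Step 8
Reactants: 14 Evans-syn adduct
Product: 16 (1S,2S)-1-[4-(benzyloxy)-3-methoxyphenyl]-2-[4-(TBSO-methyl)-2,6-dimethoxyphenoxy]propane-1,3-diol (threo diol), via beta-hydroxy aldehyde 15 (not isolated)
Conditions: NaBH4 (4 equiv), THF/H2O (4:1), 0 °C to rt
Reagents that add atoms: none
Why: Reductive cleavage of the N-acyloxazolidinone, in which hydride attacks the more electrophilic exocyclic imide carbonyl and aldehyde 15 is reduced faster than it can enolise, so C7 and C8 are kept and the auxiliary is recovered.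

Step 9
Reactants: 16 threo diol
Product: 17 (1S,2S)-1-[4-(benzyloxy)-3-methoxyphenyl]-3-(TBSO)-2-[4-(TBSO-methyl)-2,6-dimethoxyphenoxy]propan-1-ol
Conditions: TBSCl (1.05 equiv), imidazole (2 equiv), CH2Cl2, −10 to 0 °C
Reagents that add atoms: tert-butyldimethylsilyl chloride, CC(C)(C)[Si](C)(C)Cl
Why: Selective silyl ether formation, because the primary C9-OH reacts far faster than the hindered secondary benzylic C7-OH with one equivalent of TBSCl; no stereocentre is touched.

Step 10
Reactants: 17 threo C9-O-TBS alcohol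
Product: 19 (1R,2S)-1-[4-(benzyloxy)-3-methoxyphenyl]-3-(TBSO)-2-[4-(TBSO-methyl)-2,6-dimethoxyphenoxy]propyl 4-nitrobenzoate, via alkoxyphosphonium 4-nitrobenzoate 18 (not isolated)
Conditions: 4-nitrobenzoic acid (2 equiv), PPh3 (2 equiv), DIAD (2 equiv), THF, −20 °C to rt
Reagents that add atoms: 4-nitrobenzoic acid, OC(=O)c1ccc(cc1)[N+](=O)[O-]; triphenylphosphine, c1ccc(cc1)P(c1ccccc1)c1ccccc1 (its atoms stay in 18 only)
Why: Mitsunobu reaction with an acidic carboxylate suited to hindered alcohols, in which SN2 displacement of 18 inverts C7 from S to R while C8 is untouched, and any leakage through a benzylic cation gives only the chromatographically separable threo diastereomer, never the enantiomer.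

Step 11
Reactants: 19 erythro 4-nitrobenzoate
Product: 20 (1R,2S)-1-[4-(benzyloxy)-3-methoxyphenyl]-3-(TBSO)-2-[4-(TBSO-methyl)-2,6-dimethoxyphenoxy]propan-1-ol
Conditions: K2CO3 (0.3 equiv), MeOH/THF (2:1), 0 °C to rt
Reagents that add atoms: none
Why: Base-catalysed transesterification cleaves the activated ester at the acyl–oxygen bond, so the C7–O bond and its R configuration are retained, and any C9-to-C7 silyl shift would be harmless because both silyl groups fall in step 12.

Step 12
Reactants: 20 erythro bis-TBS alcohol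
Product: 21 (1R,2S)-1-[4-(benzyloxy)-3-methoxyphenyl]-2-[4-(hydroxymethyl)-2,6-dimethoxyphenoxy]propane-1,3-diol
Conditions: TBAF (3 equiv), AcOH (3 equiv), THF, 0 °C to rt
Reagents that add atoms: none
Why: Fluoride-driven desilylation (strong Si–F bond) removes both primary TBS ethers, and the acetic acid buffer keeps the medium near neutral so the electron-rich benzylic carbinol is neither ionised nor epimerised.

Step 13
Reactants: 21 O-benzyl triol
Product: 22 (1R,2S)-1-(4-hydroxy-3-methoxyphenyl)-2-[4-(hydroxymethyl)-2,6-dimethoxyphenoxy]propane-1,3-diol (target)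
Conditions: H2 (1 atm), 10% Pd/C, EtOAc/EtOH (1:1), rt, stopped at full conversion (about 1–2 h), filtration through Celite
Reagents that add atoms: none
Why: Catalytic hydrogenolysis, in which the aryl benzyl ether is cleaved much faster than benzylic alcohols on Pd/C in neutral medium, so both carbinols and both stereocentres survive and the polar product needs only filtration.

## Compound list
1 | vanillin | COc1cc(C=O)ccc1O | starting material
2 | 4-(benzyloxy)-3-methoxybenzaldehyde | COc1cc(C=O)ccc1OCc1ccccc1 | intermediate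
3 | syringaldehyde | COc1cc(C=O)cc(OC)c1O | starting material
4 | ethyl bromoacetate | CCOC(=O)CBr | starting material
5 | ethyl 2-(4-formyl-2,6-dimethoxyphenoxy)acetate | CCOC(=O)COc1c(OC)cc(C=O)cc1OC | intermediate
6 | ethyl 2-[4-(hydroxymethyl)-2,6-dimethoxyphenoxy]acetate | CCOC(=O)COc1c(OC)cc(CO)cc1OC | intermediate
7 | ethyl 2-[4-(TBSO-methyl)-2,6-dimethoxyphenoxy]acetate | CCOC(=O)COc1c(OC)cc(CO[Si](C)(C)C(C)(C)C)cc1OC | intermediate
8 | 2-[4-(TBSO-methyl)-2,6-dimethoxyphenoxy]acetic acid | OC(=O)COc1c(OC)cc(CO[Si](C)(C)C(C)(C)C)cc1OC | intermediate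
9 | (R)-4-benzyl-1,3-oxazolidin-2-one | O=C1OC[C@@H](Cc2ccccc2)N1 | starting material
10 | mixed pivalic anhydride of 8 (not isolated) | CC(C)(C)C(=O)OC(=O)COc1c(OC)cc(CO[Si](C)(C)C(C)(C)C)cc1OC | intermediate
11 | (4R)-4-benzyl-3-{2-[4-(TBSO-methyl)-2,6-dimethoxyphenoxy]acetyl}-1,3-oxazolidin-2-one | O=C1OC[C@@H](Cc2ccccc2)N1C(=O)COc1c(OC)cc(CO[Si](C)(C)C(C)(C)C)cc1OC | intermediate
12 | Z-dibutylboron enolate of 11 (not isolated) | CCCCB(CCCC)O/C(=C\Oc1c(OC)cc(CO[Si](C)(C)C(C)(C)C)cc1OC)N1C(=O)OC[C@H]1Cc1ccccc1 | intermediate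
13 | dibutylboron aldolate of 14 (not isolated) | COc1cc([C@H](OB(CCCC)CCCC)[C@H](C(=O)N2C(=O)OC[C@H]2Cc2ccccc2)Oc2c(OC)cc(CO[Si](C)(C)C(C)(C)C)cc2OC)ccc1OCc1ccccc1 | intermediate
14 | (4R)-auxiliary (2R,3S) Evans-syn aldol adduct | COc1cc([C@H](O)[C@H](C(=O)N2C(=O)OC[C@H]2Cc2ccccc2)Oc2c(OC)cc(CO[Si](C)(C)C(C)(C)C)cc2OC)ccc1OCc1ccccc1 | intermediate
15 | (2R,3S)-3-[4-(benzyloxy)-3-methoxyphenyl]-2-[4-(TBSO-methyl)-2,6-dimethoxyphenoxy]-3-hydroxypropanal (not isolated) | COc1cc([C@H](O)[C@H](C=O)Oc2c(OC)cc(CO[Si](C)(C)C(C)(C)C)cc2OC)ccc1OCc1ccccc1 | intermediate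
16 | (1S,2S) threo diol | COc1cc([C@H](O)[C@H](CO)Oc2c(OC)cc(CO[Si](C)(C)C(C)(C)C)cc2OC)ccc1OCc1ccccc1 | intermediate
17 | (1S,2S) threo C9-O-TBS alcohol | COc1cc([C@H](O)[C@H](CO[Si](C)(C)C(C)(C)C)Oc2c(OC)cc(CO[Si](C)(C)C(C)(C)C)cc2OC)ccc1OCc1ccccc1 | intermediate
18 | alkoxyphosphonium 4-nitrobenzoate of 17 (not isolated) | COc1cc([C@H](O[P+](c2ccccc2)(c2ccccc2)c2ccccc2)[C@H](CO[Si](C)(C)C(C)(C)C)Oc2c(OC)cc(CO[Si](C)(C)C(C)(C)C)cc2OC)ccc1OCc1ccccc1.[O-]C(=O)c1ccc(cc1)[N+](=O)[O-] | intermediate
19 | (1R,2S) erythro 4-nitrobenzoate | COc1cc([C@@H](OC(=O)c2ccc(cc2)[N+](=O)[O-])[C@H](CO[Si](C)(C)C(C)(C)C)Oc2c(OC)cc(CO[Si](C)(C)C(C)(C)C)cc2OC)ccc1OCc1ccccc1 | intermediate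
20 | (1R,2S) erythro bis-TBS alcohol | COc1cc([C@@H](O)[C@H](CO[Si](C)(C)C(C)(C)C)Oc2c(OC)cc(CO[Si](C)(C)C(C)(C)C)cc2OC)ccc1OCc1ccccc1 | intermediate
21 | (1R,2S)-1-[4-(benzyloxy)-3-methoxyphenyl]-2-[4-(hydroxymethyl)-2,6-dimethoxyphenoxy]propane-1,3-diol | COc1cc([C@@H](O)[C@H](CO)Oc2c(OC)cc(CO)cc2OC)ccc1OCc1ccccc1 | intermediate
22 | (1R,2S)-1-(4-hydroxy-3-methoxyphenyl)-2-[4-(hydroxymethyl)-2,6-dimethoxyphenoxy]propane-1,3-diol | COc1cc([C@@H](O)[C@H](CO)Oc2c(OC)cc(CO)cc2OC)ccc1O | target

## Step count and risks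
Total step count: 13. Longest linear sequence: 12 steps (steps 2–13, from syringaldehyde 3).

**Step 7 (aldol).** The risk is a sluggish addition of the crowded aryloxy enolate to an electron-rich aldehyde, or an eroded diastereomer ratio. The fallback sets out from acid 8 and comes back at diol 16.
- Acid 8 is coupled with commercial (R)-4-benzyl-1,3-thiazolidine-2-thione (EDC·HCl, DMAP, CH2Cl2) to give the N-acylthiazolidinethione F1.
- F1 is treated with TiCl4 (1.05 equiv), i-Pr2NEt (1.1 equiv) and N-methylpyrrolidinone (1 equiv) in CH2Cl2 at −78 to 0 °C, then with aldehyde 2.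
- The non-chelated chair transition state gives the Evans-syn thiazolidinethione adduct F2, with the same (2R,3S) arrangement as 14.
- The very labile thione auxiliary is displaced by NaBH4 in THF/EtOH at 0 °C, giving 16.

**Step 10 (Mitsunobu inversion).** The risk is partial ionisation of the electron-rich benzylic position, or no reaction for steric reasons. The fallback sets out from 17 and comes back at 20.
- Alcohol 17 is oxidised with Dess–Martin periodinane and NaHCO3 in CH2Cl2 at 0 °C to the (2S)-aryl ketone F3.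
- F3 is reduced at once with Zn(BH4)2 in Et2O at −78 to −30 °C.
- Zinc chelation of the carbonyl and aryloxy oxygens exposes the face opposite CH2OTBS (Cram chelate model), which delivers the 7R erythro alcohol 20.
- Any threo isomer formed is 17 itself. It is separated by chromatography and recycled.

**Step 13 (hydrogenolysis).** The risk is over-reduction of the free benzylic alcohols, above all the primary one on ring B. The fallback sets out from 20 and comes back at 22, with the order of the two deprotections reversed.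
- Compound 20 is hydrogenolysed (H2, 10% Pd/C, EtOAc) while C9-OH and the ring B carbinol are still silyl ethers, giving the bis-TBS phenol F4.
- TBAF/AcOH in THF then removes both silyl groups, so the last bond-breaking event is fluoride-mediated and gives 22.

## Further compounds
F1 | step 7 | (4R)-4-benzyl-3-{2-[4-(TBSO-methyl)-2,6-dimethoxyphenoxy]acetyl}-1,3-thiazolidine-2-thione | S=C1SC[C@@H](Cc2ccccc2)N1C(=O)COc1c(OC)cc(CO[Si](C)(C)C(C)(C)C)cc1OC
F2 | step 7 | (4R)-thiazolidinethione (2R,3S) Evans-syn aldol adduct | COc1cc([C@H](O)[C@H](C(=O)N2C(=S)SC[C@H]2Cc2ccccc2)Oc2c(OC)cc(CO[Si](C)(C)C(C)(C)C)cc2OC)ccc1OCc1ccccc1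
F3 | step 10 | (2S)-1-[4-(benzyloxy)-3-methoxyphenyl]-3-(TBSO)-2-[4-(TBSO-methyl)-2,6-dimethoxyphenoxy]propan-1-one | COc1cc(C(=O)[C@H](CO[Si](C)(C)C(C)(C)C)Oc2c(OC)cc(CO[Si](C)(C)C(C)(C)C)cc2OC)ccc1OCc1ccccc1
F4 | step 13 | (1R,2S)-1-(4-hydroxy-3-methoxyphenyl)-3-(TBSO)-2-[4-(TBSO-methyl)-2,6-dimethoxyphenoxy]propan-1-ol | COc1cc([C@@H](O)[C@H](CO[Si](C)(C)C(C)(C)C)Oc2c(OC)cc(CO[Si](C)(C)C(C)(C)C)cc2OC)ccc1O
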